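The readings are simulated with constants of no real substance; noise was put on by code.

The complex with one exchanged stands level at 10.6% of the starting complex charged, the mean of the west readings from 40.0 h on; that is 0.0169 M against 0.192 M of incoming ligand charged, and west is this very flask, followed so far.

- west: starting complex 0.16 M; incoming ligand 0.192 M; the very flask that is asked about, followed so far
- flask: starting complex 0.16 M; incoming ligand 0.192 M; time 8.0 d

west run (percent of the starting complex charged)

| time / h | complex with one exchanged / % | starting complex / % |
|---|---|---|
| 8.00 | 7.1 | 59.0 |
| 20.0 | 9.8 | 57.0 |
| 40.0 | 10.7 | 57.9 |
| 60.0 | 10.0 | 56.7 |
| 96.0 | 11.1 | 55.6 |
| 120 | 10.5 | 56.0 |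

(scatter of a reading: 0.5 percentage points)

- additions leave the volume as it is

- grey: at 8.0 d add starting complex, 50.0% of the amount charged, then wait 8.0 d
- amber: change nothing and wait 8.0 d more
- teal: at 8.0 d add incoming ligand, 100% of the amount charged, then wait 8.0 d
- red: at 8.0 d take out 90% of the leaving ligand then present, then wait 8.0 d

- complex with one exchanged, in percent of the starting complex first charged, at 8.0 d
- which option adds most complex with one exchanged ("none" when 2 percentage points or less is all one gets) (grey / amber / teal / red / none)
- complex with one exchanged present, in percent of the starting complex first charged, after amber
- complex with one exchanged present, in percent of the starting complex first charged, after teal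

Taken first, the main step turns starting complex and incoming ligand into complex with one exchanged and leaving ligand, and the flask holds more incoming ligand than starting complex, yet the west run still shows 56.0% starting complex at 120 h. The next process is a hidden share: 33.9% of the starting complex charged is unaccounted for at 8.00 h and 33.5% at 120 h, about a third both times and level within the scatter, while the complex with one exchanged grows by 3.4 percentage points between those readings, so in the west run the hidden share has levelled before the complex with one exchanged does. Counted one for one, the level of the complex with one exchanged accounts for 8.81% of the incoming ligand charged, and the reckoning here commits to a further process: incoming ligand consumes itself two at a time, at a rate going with its square, while the exchange goes with its first power. Joining the two ends gives plateau = level × ln(1 + charge/level), which returns 0.00446 M: this is the crossover level, the concentration of incoming ligand at which pairing and exchange consume it at equal rates. The plateau is thus the yield of a single charge, so this reckoning puts the flask at 10.6% now and after amber, gives grey and red no gain beyond the margin since they bring no incoming ligand, and puts teal, with a second charge at the same level, near 21.1%.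

The forecast gave 10.6% now, 10.6% after amber, 10.5% after teal and grey as best, holding that “Both steps look equilibrated”, and so parts from this reckoning on teal and on the best option.

The flask gives 11.3% now, 11.3% after amber and 19.3% after teal, and teal is best with 8.1 points gained, against 0.029 points for grey and 0.026 points for red.

    starting complex + incoming ligand → leaving ligand + complex with one exchanged (k = 0.230 M⁻¹ h⁻¹)
    complex with one exchanged + incoming ligand → leaving ligand + complex with two exchanged (k = 0.120 M⁻¹ h⁻¹)
    complex with two exchanged + incoming ligand → leaving ligand + complex with three exchanged (k = 1.20 M⁻¹ h⁻¹)
    2 incoming ligand → homo dimer (k = 2.30 M⁻¹ h⁻¹)
    starting complex ⇌ dormant form (K = 0.580, k = 0.290 h⁻¹)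

A neighbour flask with the same starting complex, charged with 0.048 M of incoming ligand, reckons at 6.87% from the crossover level and gives 7.23%. This flask has come to rest: at 192 h the incoming ligand, its limiting reagent, stands at 0.0288% of its charge, which is 5.52 × 10⁻⁵ M, far below the 0.00446 M level, and counted one for one that remainder equals 0.0345% of the starting complex charged. At 1920 h the complex with one exchanged in this flask still stands at 11.3%, and amber's further 8.0 d adds 0.026 points.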